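Halimane numbering (ring A: C1–C5, C10; ring B: C5–C10). Ring B is disconnected at C5–C6 and C9–C10. The C1=C10 olefin beside the quaternary C9, together with the lone methyl on C8, is read as a latent ring-B 9(10)-en-8-one. The key step is therefore a Robinson annulation: the regiodefined C5 enolate of a ring-A ketone (C10 carbonyl; C4 quaternary centre set by asymmetric conjugate addition) adds to an α-silyl vinyl ketone that carries the complete side chain (C5–C6), and aldol condensation closes ring B (C9–C10). Deconjugative methylation at C9 then shifts the olefin to C1=C10, and the C8 carbonyl is turned into the C8 methyl.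

Key step: step 6

Remark: in this numbering C4 is the quaternary carbon bearing CO2Me, C5 the ring-fusion CH, C10 the ring-fusion sp2 carbon, C9 the quaternary carbon bearing a methyl and the C11–C15 side chain, and C8 the CH(CH3) carbon; compounds 1, 5 and 9 and all reagents are taken to be commercial.

Step 1
Reactants: 1 but-2-yn-1-ol
Product: 2 (but-2-yn-1-yloxy)(tert-butyl)diphenylsilane
Conditions: TBDPSCl, imidazole, CH2Cl2, 0 °C → rt
Reagents that add atoms: tert-butyl(chloro)diphenylsilane, CC(C)(C)[Si](Cl)(c1ccccc1)c1ccccc1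
Why: Silyl ether formation at a primary alcohol; the TBDPS ether is chosen because it should survive the alkoxide, organometallic and hydrogenation steps that follow.

Step 2
Reactants: 2 (but-2-yn-1-yloxy)(tert-butyl)diphenylsilane
Product: 4 tert-butyl{[(E)-3-iodobut-2-en-1-yl]oxy}diphenylsilane, via alkenylzirconocene 3 (not isolated)
Conditions: Cp2Zr(H)Cl (2 equiv), THF, 50 °C; then I2, 0 °C
Reagents that add atoms: iodine, II
Why: syn-Hydrozirconation followed by iodinolysis with retention (hydrozirconation–iodination); with excess hydride the alkenylzirconium isomers should equilibrate to the one with zirconium on the methyl-bearing carbon, remote from the bulky silyloxymethyl group, so that the (E)-iodide with iodine trans to CH2O results.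

Step 3
Reactants: 4 tert-butyl{[(E)-3-iodobut-2-en-1-yl]oxy}diphenylsilane and 5 (4-ethoxy-4-oxobutyl)zinc bromide
Product: 6 ethyl (E)-7-[(tert-butyldiphenylsilyl)oxy]-5-methylhept-5-enoate
Conditions: Pd(PPh3)4 (5 mol %), THF, 50 °C
Reagents that add atoms: none
Why: Negishi sp3–sp2 cross-coupling, which tolerates the ester and proceeds with retention of olefin geometry, so the (E)-trisubstituted C13=C14 olefin of the side chain is fixed here.

Step 4
Reactants: 6 ethyl (E)-7-[(tert-butyldiphenylsilyl)oxy]-5-methylhept-5-enoate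
Product: 8 (E)-9-[(tert-butyldiphenylsilyl)oxy]-7-methyl-2-(trimethylsilyl)nona-1,7-dien-3-one, via Weinreb amide 7 (not isolated)
Conditions: MeNH(OMe)·HCl, iPrMgCl, THF, −20 °C; then CH2=C(SiMe3)MgBr (from CH2=C(SiMe3)Br and Mg), −20 → 0 °C; aq. NH4Cl
Reagents that add atoms: (1-(trimethylsilyl)vinyl)magnesium bromide, C=C([Mg]Br)[Si](C)(C)C; N,O-dimethylhydroxylamine hydrochloride, CNOC.Cl (its atoms stay only in intermediate 7)
Why: One-pot Weinreb ketone synthesis: the magnesium amide turns the ester into the N-methoxy-N-methylamide 7, whose chelated adduct with the α-silylvinyl Grignard reagent should collapse only on work-up, which avoids over-addition and delivers an α-silyl enone that serves as a non-polymerising vinyl ketone equivalent in step 6.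

Step 5
Reactants: 9 methyl 3-oxocyclohex-1-ene-1-carboxylate
Product: 11 methyl (S)-1-methyl-3-[(trimethylsilyl)oxy]cyclohex-2-ene-1-carboxylate, via methylzinc enolate 10 (not isolated)
Conditions: Me2Zn, (CuOTf)2·C6H6 (2.5 mol %), chiral N-heterocyclic carbene ligand (5 mol %, from its imidazolinium salt), Et2O, −30 °C; then TMSOTf, Et3N, −30 → 0 °C
Reagents that add atoms: dimethylzinc, C[Zn]C; trimethylsilyl trifluoromethanesulfonate, C[Si](C)(C)OS(=O)(=O)C(F)(F)F
Why: Copper-catalysed asymmetric conjugate addition of a methylzinc reagent to the ester-bearing β-carbon of the enone should set the C4 quaternary stereocentre as (S) under control of the chiral ligand (its enantiomer is chosen accordingly), and O-silylation of the zinc enolate stores the enolate regiochemistry (C5=C10) for the annulation.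

Step 6
Reactants: 11 methyl (S)-1-methyl-3-[(trimethylsilyl)oxy]cyclohex-2-ene-1-carboxylate and 8 (E)-9-[(tert-butyldiphenylsilyl)oxy]-7-methyl-2-(trimethylsilyl)nona-1,7-dien-3-one
Product: 15 methyl (1S,8aR)-5-[(3E)-5-[(tert-butyldiphenylsilyl)oxy]-3-methylpent-3-en-1-yl]-1-methyl-6-oxo-1,2,3,4,6,7,8,8a-octahydronaphthalene-1-carboxylate, via potassium enolate 12 (not isolated), via silylated diketone 13 (not isolated), via diketone 14 (not isolated)
Conditions: KOtBu (1.0 equiv), THF, −20 °C; 8, −78 → −20 °C; then NaOMe, MeOH, 50 °C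
Reagents that add atoms: none
Why: Potassium tert-butoxide cleaves the O–Si bond of 11 and releases enolate 12 with its double bond fixed at C5=C10, which adds in a Michael reaction to the unsubstituted terminus of α-silyl enone 8 (C5–C6) to give 13; methoxide then removes the α-silyl group (14), the C9 enolate of the chain ketone adds to the C10 carbonyl, and E1cB loss of water gives the C9=C10 enone (C9–C10). The closest known reaction type is the Robinson annulation in its variant with a regiodefined enolate and an α-silyl vinyl ketone. Ring B closes in a 6-(enolexo)-exo-trig aldol addition; the competing bridged ketol from the C1 enolate is reversible and is drained by the irreversible dehydration. The only new stereocentre, C5, is controlled by the C4 quaternary centre: the enone should approach anti to the pseudo-axial methyl and gauche to the flat ester, so that C6 ends cis to the ester, and the same isomer (equatorial methyl, axial ester at C4) is the favoured one if C5 equilibrates at the diketone stage. The step needs C5-versus-C1 regioselectivity, secured by the position of the silyl enol ether, and clean 1,4-addition without oligomerisation, secured by the α-silyl group of 8.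

Step 7
Reactants: 15 methyl (1S,8aR)-5-[(3E)-5-[(tert-butyldiphenylsilyl)oxy]-3-methylpent-3-en-1-yl]-1-methyl-6-oxo-1,2,3,4,6,7,8,8a-octahydronaphthalene-1-carboxylate
Product: 17 methyl (1S,5R,8aR)-5-[(3E)-5-[(tert-butyldiphenylsilyl)oxy]-3-methylpent-3-en-1-yl]-1,5-dimethyl-6-oxo-1,2,3,5,6,7,8,8a-octahydronaphthalene-1-carboxylate, via potassium dienolate 16 (not isolated)
Conditions: KOtBu (1.1 equiv), MeI (3 equiv), tBuOH–THF, 0 °C → rt
Reagents that add atoms: iodomethane, CI
Why: Deconjugative α-alkylation of an extended enolate: γ-deprotonation should occur at the unhindered C1 methylene to give the heteroannular (transoid) dienolate 16 rather than the homoannular one through the neopentyl C5–H, and methyl iodide should attack C9 on the α-face, syn to the axial H5 and anti to the pseudo-axial C4 ester that screens the β-face from its peri position, which creates the C9 quaternary stereocentre (methyl cis to H5) and leaves the olefin at C1=C10, where it cannot return into conjugation.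

Step 8
Reactants: 17 methyl (1S,5R,8aR)-5-[(3E)-5-[(tert-butyldiphenylsilyl)oxy]-3-methylpent-3-en-1-yl]-1,5-dimethyl-6-oxo-1,2,3,5,6,7,8,8a-octahydronaphthalene-1-carboxylate
Product: 18 methyl (1S,5S,8aR)-5-[(3E)-5-[(tert-butyldiphenylsilyl)oxy]-3-methylpent-3-en-1-yl]-1,5-dimethyl-6-methylidene-1,2,3,5,6,7,8,8a-octahydronaphthalene-1-carboxylate
Conditions: Ph3PCH3Br, KOtBu, toluene, 90 °C
Reagents that add atoms: methylenetriphenylphosphorane, C=P(c1ccccc1)(c1ccccc1)c1ccccc1
Why: Wittig methylenation under forcing conditions, feasible because the ketone is the only reactive carbonyl (the neopentyl ester has no α-hydrogen and should not be attacked by the ylide) and no stereocentre can epimerise.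

Step 9
Reactants: 18 methyl (1S,5S,8aR)-5-[(3E)-5-[(tert-butyldiphenylsilyl)oxy]-3-methylpent-3-en-1-yl]-1,5-dimethyl-6-methylidene-1,2,3,5,6,7,8,8a-octahydronaphthalene-1-carboxylate
Product: 19 methyl (1S,5S,6R,8aR)-5-[(3E)-5-[(tert-butyldiphenylsilyl)oxy]-3-methylpent-3-en-1-yl]-1,5,6-trimethyl-1,2,3,5,6,7,8,8a-octahydronaphthalene-1-carboxylate
Conditions: H2 (1 atm), RhCl(PPh3)3 (10 mol %), toluene–EtOH, rt
Reagents that add atoms: none
Why: Homogeneous hydrogenation with RhCl(PPh3)3 should reduce only the 1,1-disubstituted exocyclic olefin and leave the two trisubstituted olefins, and hydrogen should be delivered to C8 from the β-face, which is open because C10 is trigonal whereas the α-face is blocked by the axial C9 methyl, giving the equatorial C8 methyl cis to the C9 methyl (8R).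

Step 10
Reactants: 19 methyl (1S,5S,6R,8aR)-5-[(3E)-5-[(tert-butyldiphenylsilyl)oxy]-3-methylpent-3-en-1-yl]-1,5,6-trimethyl-1,2,3,5,6,7,8,8a-octahydronaphthalene-1-carboxylate
Product: 20 methyl (1S,5S,6R,8aR)-5-[(3E)-5-hydroxy-3-methylpent-3-en-1-yl]-1,5,6-trimethyl-1,2,3,5,6,7,8,8a-octahydronaphthalene-1-carboxylate
Conditions: HF·pyridine, pyridine–THF, 0 °C → rt
Reagents that add atoms: none
Why: Fluoride-driven cleavage of the silyl ether (Si–F bond formation), buffered by pyridine so that the methyl ester and the olefins should be untouched.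

Step 11
Reactants: 20 methyl (1S,5S,6R,8aR)-5-[(3E)-5-hydroxy-3-methylpent-3-en-1-yl]-1,5,6-trimethyl-1,2,3,5,6,7,8,8a-octahydronaphthalene-1-carboxylate
Product: 21 methyl (1S,5S,6R,8aR)-5-[(3E)-5-(formyloxy)-3-methylpent-3-en-1-yl]-1,5,6-trimethyl-1,2,3,5,6,7,8,8a-octahydronaphthalene-1-carboxylate (CNP0188193.1)
Conditions: HCO2H/Ac2O (premixed, 50 °C), pyridine, CH2Cl2, 0 °C
Reagents that add atoms: acetic formic anhydride, CC(=O)OC=O
Why: O-Acylation (formylation) of the primary allylic alcohol with the mixed anhydride, which transfers the more electrophilic formyl group; no stereocentre is involved.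

Compound list
1 | but-2-yn-1-ol | CC#CCO | starting material
2 | (but-2-yn-1-yloxy)(tert-butyl)diphenylsilane | CC#CCO[Si](c1ccccc1)(c1ccccc1)C(C)(C)C | intermediate
3 | chlorobis(cyclopentadienyl)[(E)-4-[(tert-butyldiphenylsilyl)oxy]but-2-en-2-yl]zirconium (alkenylzirconocene, Zr trans to CH2O) | C/C(=C\CO[Si](c1ccccc1)(c1ccccc1)C(C)(C)C)[Zr](Cl)(C1C=CC=C1)C1C=CC=C1 | intermediate
4 | tert-butyl{[(E)-3-iodobut-2-en-1-yl]oxy}diphenylsilane | C/C(I)=C\CO[Si](c1ccccc1)(c1ccccc1)C(C)(C)C | intermediate
5 | (4-ethoxy-4-oxobutyl)zinc bromide | CCOC(=O)CCC[Zn]Br | starting material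
6 | ethyl (E)-7-[(tert-butyldiphenylsilyl)oxy]-5-methylhept-5-enoate | CCOC(=O)CCC/C(C)=C/CO[Si](c1ccccc1)(c1ccccc1)C(C)(C)C | intermediate
7 | (E)-7-[(tert-butyldiphenylsilyl)oxy]-N-methoxy-N,5-dimethylhept-5-enamide (Weinreb amide) | CON(C)C(=O)CCC/C(C)=C/CO[Si](c1ccccc1)(c1ccccc1)C(C)(C)C | intermediate
8 | (E)-9-[(tert-butyldiphenylsilyl)oxy]-7-methyl-2-(trimethylsilyl)nona-1,7-dien-3-one | C=C([Si](C)(C)C)C(=O)CCC/C(C)=C/CO[Si](c1ccccc1)(c1ccccc1)C(C)(C)C | intermediate
9 | methyl 3-oxocyclohex-1-ene-1-carboxylate | COC(=O)C1=CC(=O)CCC1 | starting material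
10 | methyl (S)-1-methyl-3-[(methylzincio)oxy]cyclohex-2-ene-1-carboxylate (methylzinc enolate) | COC(=O)[C@@]1(C)CCCC(O[Zn]C)=C1 | intermediate
11 | methyl (S)-1-methyl-3-[(trimethylsilyl)oxy]cyclohex-2-ene-1-carboxylate | COC(=O)[C@@]1(C)CCCC(O[Si](C)(C)C)=C1 | intermediate
12 | potassium (S)-3-(methoxycarbonyl)-3-methylcyclohex-1-en-1-olate (potassium enolate) | COC(=O)[C@@]1(C)CCCC([O-])=C1.[K+] | intermediate
13 | methyl (1S,2S)-2-[(7E)-9-[(tert-butyldiphenylsilyl)oxy]-7-methyl-3-oxo-2-(trimethylsilyl)non-7-en-1-yl]-1-methyl-3-oxocyclohexane-1-carboxylate (silylated diketone, both epimers at the silylated carbon) | COC(=O)[C@@]1(C)CCCC(=O)[C@H]1CC([Si](C)(C)C)C(=O)CCC/C(C)=C/CO[Si](c2ccccc2)(c2ccccc2)C(C)(C)C | intermediate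
14 | methyl (1S,2S)-2-[(7E)-9-[(tert-butyldiphenylsilyl)oxy]-7-methyl-3-oxonon-7-en-1-yl]-1-methyl-3-oxocyclohexane-1-carboxylate (diketone) | COC(=O)[C@@]1(C)CCCC(=O)[C@H]1CCC(=O)CCC/C(C)=C/CO[Si](c2ccccc2)(c2ccccc2)C(C)(C)C | intermediate
15 | methyl (1S,8aR)-5-[(3E)-5-[(tert-butyldiphenylsilyl)oxy]-3-methylpent-3-en-1-yl]-1-methyl-6-oxo-1,2,3,4,6,7,8,8a-octahydronaphthalene-1-carboxylate | COC(=O)[C@@]1(C)CCCC2=C(CC/C(C)=C/CO[Si](c3ccccc3)(c3ccccc3)C(C)(C)C)C(=O)CC[C@@H]12 | intermediate
16 | potassium dienolate of 15 (C8–O−, C8=C9, C1=C10; 4S,5R) | COC(=O)[C@@]1(C)CCC=C2[C@H]1CCC([O-])=C2CC/C(C)=C/CO[Si](c3ccccc3)(c3ccccc3)C(C)(C)C.[K+] | intermediate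
17 | methyl (1S,5R,8aR)-5-[(3E)-5-[(tert-butyldiphenylsilyl)oxy]-3-methylpent-3-en-1-yl]-1,5-dimethyl-6-oxo-1,2,3,5,6,7,8,8a-octahydronaphthalene-1-carboxylate | COC(=O)[C@@]1(C)CCC=C2[C@H]1CCC(=O)[C@]2(C)CC/C(C)=C/CO[Si](c3ccccc3)(c3ccccc3)C(C)(C)C | intermediate
18 | methyl (1S,5S,8aR)-5-[(3E)-5-[(tert-butyldiphenylsilyl)oxy]-3-methylpent-3-en-1-yl]-1,5-dimethyl-6-methylidene-1,2,3,5,6,7,8,8a-octahydronaphthalene-1-carboxylate | COC(=O)[C@@]1(C)CCC=C2[C@H]1CCC(=C)[C@]2(C)CC/C(C)=C/CO[Si](c3ccccc3)(c3ccccc3)C(C)(C)C | intermediate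
19 | methyl (1S,5S,6R,8aR)-5-[(3E)-5-[(tert-butyldiphenylsilyl)oxy]-3-methylpent-3-en-1-yl]-1,5,6-trimethyl-1,2,3,5,6,7,8,8a-octahydronaphthalene-1-carboxylate | COC(=O)[C@@]1(C)CCC=C2[C@H]1CC[C@@H](C)[C@]2(C)CC/C(C)=C/CO[Si](c3ccccc3)(c3ccccc3)C(C)(C)C | intermediate
20 | methyl (1S,5S,6R,8aR)-5-[(3E)-5-hydroxy-3-methylpent-3-en-1-yl]-1,5,6-trimethyl-1,2,3,5,6,7,8,8a-octahydronaphthalene-1-carboxylate | COC(=O)[C@@]1(C)CCC=C2[C@H]1CC[C@@H](C)[C@]2(C)CC/C(C)=C/CO | intermediate
21 | methyl (1S,5S,6R,8aR)-5-[(3E)-5-(formyloxy)-3-methylpent-3-en-1-yl]-1,5,6-trimethyl-1,2,3,5,6,7,8,8a-octahydronaphthalene-1-carboxylate (CNP0188193.1; 4S,5R,8R,9S in halimane numbering) | COC(=O)[C@@]1(C)CCC=C2[C@H]1CC[C@@H](C)[C@]2(C)CC/C(C)=C/COC=O | target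

Total step count: 11. Longest linear sequence: 10 steps (from 1 to 21 through steps 1–4 and 6–11); step 5 is the one-step branch that supplies ring A.

Steps most likely to fail

Step 6 (key step). What may go wrong: the enone may add to the wrong face of the C5 enolate (C6 cis to the C4 methyl), or oligomerisation and proton transfer may outrun Michael addition at the neopentyl-type C5. The fallback replaces the free enolate by a Lewis-acid-organised addition and sets out from 6 and 11. Ester 6 is converted as in step 4 (through 7), but with CH2=CHMgBr in place of the silylated Grignard reagent, into the silicon-free vinyl ketone F1. A Mukaiyama–Michael addition of silyl enol ether 11 to F1 (TiCl4, CH2Cl2, −78 °C), in which titanium can bridge the enone carbonyl and the ring-A ester and so deliver the acceptor on the ester face, should give diketone 14, now isolated. Cyclisation and dehydration of 14 with NaOMe in MeOH brings the route back at 15.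

Step 7. What may go wrong: γ-deprotonation at C5 instead of C1 (which would move the olefin to C5=C10 and destroy C5), O-methylation, a second methylation at C7 of the product, or attack on the β-face of C9. The fallback is a neutral Stork enamine alkylation in place of the alkali dienolate and sets out from 15. Condensation with pyrrolidine (TsOH cat., toluene, removal of water) should give the heteroannular dienamine F2, the only linear dienamine available. C-Methylation at C9 with MeI in dioxane at reflux gives the iminium iodide F3, which cannot re-form an enamine towards the now quaternary C9. Hydrolysis (aq. NaOAc/AcOH) returns the route at 17.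

Step 9. What may go wrong: incomplete discrimination between the hindered exocyclic olefin and the two trisubstituted olefins, or delivery of hydrogen from the α-face. The fallback builds the C8 methyl by addition and radical deoxygenation instead of methylenation and hydrogenation and sets out from 17. Addition of MeMgBr in the presence of CeCl3 (THF, −78 °C) to the ketone gives the tertiary alcohol F4 (either C8 epimer serves). Acylation with methyl chlorooxoacetate (pyridine, DMAP) gives the methyl oxalate F5. Barton-type deoxygenation with Bu3SnH and AIBN in toluene at reflux passes through the planar tertiary C8 radical, which should take hydrogen from the open β-face opposite the axial C9 methyl; this returns the route at 19 and bypasses steps 8 and 9.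

Further compounds
F1 | step 6 | (E)-9-[(tert-butyldiphenylsilyl)oxy]-7-methylnona-1,7-dien-3-one | C=CC(=O)CCC/C(C)=C/CO[Si](c1ccccc1)(c1ccccc1)C(C)(C)C
F2 | step 7 | pyrrolidine dienamine of 15 (N on C8, C8=C9 and C1=C10; 4S,5R) | COC(=O)[C@@]1(C)CCC=C2[C@H]1CCC(N3CCCC3)=C2CC/C(C)=C/CO[Si](c4ccccc4)(c4ccccc4)C(C)(C)C
F3 | step 7 | C9-methylated pyrrolidinium (iminium) iodide of 17 | COC(=O)[C@@]1(C)CCC=C2[C@H]1CCC(=[N+]3CCCC3)[C@]2(C)CC/C(C)=C/CO[Si](c4ccccc4)(c4ccccc4)C(C)(C)C.[I-]
F4 | step 9 | tertiary alcohol from 17 (C8 bearing OH and CH3, either epimer) | COC(=O)[C@@]1(C)CCC=C2[C@H]1CCC(C)(O)[C@]2(C)CC/C(C)=C/CO[Si](c3ccccc3)(c3ccccc3)C(C)(C)C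
F5 | step 9 | methyl oxalate of F4 | COC(=O)[C@@]1(C)CCC=C2[C@H]1CCC(C)(OC(=O)C(=O)OC)[C@]2(C)CC/C(C)=C/CO[Si](c3ccccc3)(c3ccccc3)C(C)(C)C
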